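**Retrosynthetic overview**

1. The target is a (2S)-flavanone. It is reached by global desilylation of its tris-silyl ether, and the strategic disconnection is the C2–C3 bond of pyranone ring C.
2. That bond is made by a catalytic, enantioconvergent Petasis–Ferrier-type [1,3] O-to-C rearrangement of a racemic 2-aryl-4-methylidene-4H-1,3-benzodioxine. This temporary 1,3-dioxine ring is not in the target; it carries ring B on O1 and stores the C4 ketone as an exocyclic enol ether.
3. Enabling feature: the O1–C2H(aryl)–O3–C4(=CH2) enol-acetal array fused to ring A. C2 is flanked by the aryl ether O1 and the electron-rich 3,4-dioxygenated ring B, so it ionises to an oxocarbenium ion, and the same C2–O3 cleavage releases the C3 enol nucleophile.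
4. The enol acetal comes from methylenation of the 1,3-benzodioxin-4-one formed from a 3-substituted 4-methoxysalicylic acid and bis-silylated 3,4-dihydroxybenzaldehyde.
5. The C8 side chain is built first on ring A (O-allylation, Claisen rearrangement, cross-metathesis with methacrolein, Luche reduction). Rings A and B are bought, the temporary dioxinone ring is closed in step 9, and ring C in step 11.

Key step: step 11

Assumption: the sense of induction of the confined chiral acid in step 11 cannot be predicted with certainty, so the catalyst antipode that delivers the 2S configuration is taken; both antipodes are equally accessible from (R)- or (S)-BINOL.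

**Route**

Step 1
Reactants: 1 methyl 2-hydroxy-4-methoxybenzoate; 2 allyl bromide
Product: 3 methyl 4-methoxy-2-(prop-2-en-1-yloxy)benzoate
Conditions: K2CO3, DMF, 60 °C
Reagents that add atoms: none
Why: Williamson ether synthesis, in which the phenoxide of the chelated salicylate is alkylated by the reactive allylic bromide in a dipolar aprotic solvent.

Step 2
Reactants: 3 methyl 4-methoxy-2-(prop-2-en-1-yloxy)benzoate
Product: 5 methyl 2-hydroxy-4-methoxy-3-(prop-2-en-1-yl)benzoate, via ortho-dienone 4 (not isolated)
Conditions: N,N-diethylaniline, 200 °C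
Reagents that add atoms: none
Why: aromatic Claisen rearrangement, a [3,3] shift to C3 (the only unsubstituted position ortho to the ether oxygen) followed by tautomerisation of the dienone to the phenol.

Step 3
Reactants: 5 methyl 2-hydroxy-4-methoxy-3-(prop-2-en-1-yl)benzoate; 6 methacrolein
Product: 7 methyl 2-hydroxy-4-methoxy-3-[(2E)-3-methyl-4-oxobut-2-en-1-yl]benzoate
Conditions: second-generation Hoveyda–Grubbs catalyst RuCl2(H2IMes)(=CH-C6H4-2-O-i-Pr) (5 mol%), methacrolein (10 equiv), CH2Cl2, 40 °C
Reagents that add atoms: none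
Why: olefin cross-metathesis of a terminal alkene with an excess of a 2-substituted acrolein, which should give the trisubstituted enal with the (E) geometry that is thermodynamically preferred.

Step 4
Reactants: 7 methyl 2-hydroxy-4-methoxy-3-[(2E)-3-methyl-4-oxobut-2-en-1-yl]benzoate
Product: 8 methyl 2-hydroxy-3-[(2E)-4-hydroxy-3-methylbut-2-en-1-yl]-4-methoxybenzoate
Conditions: NaBH4, CeCl3·7H2O, MeOH, −20 °C
Reagents that add atoms: none
Why: Luche reduction, which is 1,2-selective for the enal, leaves the chelated methyl ester untouched and keeps the alkene geometry.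

Step 5
Reactants: 8 methyl 2-hydroxy-3-[(2E)-4-hydroxy-3-methylbut-2-en-1-yl]-4-methoxybenzoate
Product: 9 methyl 3-[(2E)-4-(tert-butyldimethylsilyloxy)-3-methylbut-2-en-1-yl]-2-hydroxy-4-methoxybenzoate
Conditions: TBSCl (1.1 equiv), imidazole, CH2Cl2, 0 °C
Reagents that add atoms: tert-butyldimethylsilyl chloride, CC(C)(C)[Si](C)(C)Cl
Why: silyl ether formation at the unhindered primary allylic alcohol, while the phenol, hydrogen-bonded to the ester and flanked by two substituents, should stay free.

Step 6
Reactants: 9 methyl 3-[(2E)-4-(tert-butyldimethylsilyloxy)-3-methylbut-2-en-1-yl]-2-hydroxy-4-methoxybenzoate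
Product: 10 3-[(2E)-4-(tert-butyldimethylsilyloxy)-3-methylbut-2-en-1-yl]-2-hydroxy-4-methoxybenzoic acid
Conditions: LiOH·H2O (6 equiv), THF/MeOH/H2O, 55 °C; then cold 1 M HCl to pH 3
Reagents that add atoms: lithium hydroxide, [Li+].[OH-]
Why: ester saponification, to which a primary alkyl silyl ether is stable, with a brief cold acidification that the silyl ether should survive.

Step 7
Reactants: 11 3,4-dihydroxybenzaldehyde
Product: 12 3,4-bis(tert-butyldimethylsilyloxy)benzaldehyde
Conditions: TBSCl (2.3 equiv), imidazole, DMF, 23 °C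
Reagents that add atoms: tert-butyldimethylsilyl chloride, CC(C)(C)[Si](C)(C)Cl
Why: silyl ether formation at both phenols, which masks the catechol with groups that survive the Lewis-acidic steps and fall in the final fluoride step.

Step 8
Reactants: 10 3-[(2E)-4-(tert-butyldimethylsilyloxy)-3-methylbut-2-en-1-yl]-2-hydroxy-4-methoxybenzoic acid
Product: 13 trimethylsilyl 3-[(2E)-4-(tert-butyldimethylsilyloxy)-3-methylbut-2-en-1-yl]-4-methoxy-2-(trimethylsilyloxy)benzoate
Conditions: (Me3Si)2NH (1.5 equiv), CH2Cl2, 40 °C; volatiles removed, crude product used directly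
Reagents that add atoms: 1,1,1,3,3,3-hexamethyldisilazane, C[Si](C)(C)N[Si](C)(C)C
Why: silylation of the carboxylic acid and the phenol by the disilazane, which prepares the hydroxy acid for a Noyori-type silyl-transfer acetalisation.

Step 9
Reactants: 13 trimethylsilyl 3-[(2E)-4-(tert-butyldimethylsilyloxy)-3-methylbut-2-en-1-yl]-4-methoxy-2-(trimethylsilyloxy)benzoate; 12 3,4-bis(tert-butyldimethylsilyloxy)benzaldehyde
Product: 14 racemic 2-[3,4-bis(tert-butyldimethylsilyloxy)phenyl]-8-[(2E)-4-(tert-butyldimethylsilyloxy)-3-methylbut-2-en-1-yl]-7-methoxy-4H-1,3-benzodioxin-4-one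
Conditions: TMSOTf (10 mol%), CH2Cl2, −78 to −40 °C; pyridine quench
Reagents that add atoms: none
Why: TMSOTf-catalysed Noyori acetalisation of a bis-silylated hydroxy acid with an aldehyde, as used for 1,3-dioxan-4-ones, driven by the formation of the disiloxane; the acetal centre is formed racemic on purpose.

Step 10
Reactants: 14 racemic 2-[3,4-bis(tert-butyldimethylsilyloxy)phenyl]-8-[(2E)-4-(tert-butyldimethylsilyloxy)-3-methylbut-2-en-1-yl]-7-methoxy-4H-1,3-benzodioxin-4-one
Product: 15 racemic 2-[3,4-bis(tert-butyldimethylsilyloxy)phenyl]-8-[(2E)-4-(tert-butyldimethylsilyloxy)-3-methylbut-2-en-1-yl]-7-methoxy-4-methylidene-4H-1,3-benzodioxine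
Conditions: Cp2TiMe2 (2.5 equiv), toluene, 65 °C, dark; filtration through basic Al2O3
Reagents that add atoms: dimethyltitanocene, C[Ti+2]C.c1cc[cH-]c1.c1cc[cH-]c1
Why: Petasis methylenation of a lactone carbonyl, a [2+2] addition and cycloreversion of the titanium methylidene that passes through no anionic tetrahedral intermediate, so the acylal should not collapse.

Step 11
Reactants: 15 racemic 2-[3,4-bis(tert-butyldimethylsilyloxy)phenyl]-8-[(2E)-4-(tert-butyldimethylsilyloxy)-3-methylbut-2-en-1-yl]-7-methoxy-4-methylidene-4H-1,3-benzodioxine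
Product: 17 (2S)-2-[3,4-bis(tert-butyldimethylsilyloxy)phenyl]-8-[(2E)-4-(tert-butyldimethylsilyloxy)-3-methylbut-2-en-1-yl]-7-methoxy-2,3-dihydro-4H-chromen-4-one, via silyl enol ether–oxocarbenium ion pair 16 (not isolated)
Conditions: confined chiral IDPi acid (BINOL-derived imidodiphosphorimidate, N-triflyl core, 3,3'-aryl groups; 5 mol%; antipode per the assumption), presilylated with allyltrimethylsilane (4.5 mol%), toluene, −60 to −40 °C; Et3N quench at low temperature
Reagents that add atoms: none
Why: Proposed new method: the N-silylated IDPi hands its silyl group to the enol-ether oxygen O3 of 15, the C2–O3 acetal bond ionises, and the O-silyl enol ether of the aryl methyl ketone and the O1=C2 aryl oxocarbenium ion, held as contact ion pair 16 by the chiral IDPi anion, recombine by C3-to-C2 bond formation, after which the silyl group returns to the catalyst; the closest known reaction types are the aluminium-Lewis-acid-promoted Petasis–Ferrier rearrangement of 4-methylidene-1,3-dioxanes to tetrahydropyran-4-ones, the chiral-phosphoric-acid-catalysed aza-Petasis–Ferrier rearrangement of hemiaminal vinyl ethers, and IDPi silylium ion-pair catalysis of Mukaiyama-type additions to oxocarbenium ions. Ring C closes in a 6-(enolendo)-endo-trig mode, an intramolecular Mukaiyama aldol-type addition to the oxocarbenium carbon. The new stereocentre C2 is controlled by the confined chiral counter-anion, which shields one face of the planar oxocarbenium ion; because ionisation erases the acetal stereocentre, both enantiomers of 15 should pass through the same achiral cation and converge on (2S)-17, just as the configuration of the acetal carbon is not transferred in classical Petasis–Ferrier rearrangements. The step needs cleavage of C2–O3 and not of C2–O1, which is secured because only C2–O3 cleavage releases a carbon nucleophile and leads irreversibly to the ketone, whereas C2–O1 cleavage can only reverse. It needs attack by the enol carbon and not by the side-chain alkene, which could capture the same cation in a Prins closure; the silyl enol ether is born in the same ionisation event and is far more nucleophilic, and the alkene is deactivated by its allylic silyloxy group. Silyl transfer is chosen over proton transfer so that the exocyclic methylidene carbon is not protonated, and the electron-rich 3,4-bis(silyloxy)phenyl ring lets the ionisation run at low temperature, where the product should not racemise by ring opening.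

Step 12
Reactants: 17 (2S)-2-[3,4-bis(tert-butyldimethylsilyloxy)phenyl]-8-[(2E)-4-(tert-butyldimethylsilyloxy)-3-methylbut-2-en-1-yl]-7-methoxy-2,3-dihydro-4H-chromen-4-one
Product: 18 (2S)-2-(3,4-dihydroxyphenyl)-8-[(2E)-4-hydroxy-3-methylbut-2-en-1-yl]-7-methoxy-2,3-dihydro-4H-chromen-4-one
Conditions: HF·pyridine, pyridine/THF, 0 to 23 °C
Reagents that add atoms: none
Why: fluoride-mediated cleavage of the two aryl silyl ethers and the primary alkyl silyl ether under acidic conditions, in which no 4'-phenoxide forms, so ring opening of the flavanone to the chalcone and loss of the C2 configuration should not occur.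

**Compound list**

1 | methyl 2-hydroxy-4-methoxybenzoate | COC(=O)c1ccc(OC)cc1O | starting material
2 | allyl bromide (3-bromoprop-1-ene) | C=CCBr | starting material
3 | methyl 4-methoxy-2-(prop-2-en-1-yloxy)benzoate | COC(=O)c1ccc(OC)cc1OCC=C | intermediate
4 | methyl 4-methoxy-6-oxo-5-(prop-2-en-1-yl)cyclohexa-1,3-diene-1-carboxylate (racemic ortho-dienone, not isolated) | COC(=O)C1=CC=C(OC)C(CC=C)C1=O | intermediate
5 | methyl 2-hydroxy-4-methoxy-3-(prop-2-en-1-yl)benzoate | COC(=O)c1ccc(OC)c(CC=C)c1O | intermediate
6 | methacrolein (2-methylprop-2-enal) | CC(=C)C=O | starting material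
7 | methyl 2-hydroxy-4-methoxy-3-[(2E)-3-methyl-4-oxobut-2-en-1-yl]benzoate | COC(=O)c1ccc(OC)c(C/C=C(\C)C=O)c1O | intermediate
8 | methyl 2-hydroxy-3-[(2E)-4-hydroxy-3-methylbut-2-en-1-yl]-4-methoxybenzoate | COC(=O)c1ccc(OC)c(C/C=C(\C)CO)c1O | intermediate
9 | methyl 3-[(2E)-4-(tert-butyldimethylsilyloxy)-3-methylbut-2-en-1-yl]-2-hydroxy-4-methoxybenzoate | COC(=O)c1ccc(OC)c(C/C=C(\C)CO[Si](C)(C)C(C)(C)C)c1O | intermediate
10 | 3-[(2E)-4-(tert-butyldimethylsilyloxy)-3-methylbut-2-en-1-yl]-2-hydroxy-4-methoxybenzoic acid | OC(=O)c1ccc(OC)c(C/C=C(\C)CO[Si](C)(C)C(C)(C)C)c1O | intermediate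
11 | 3,4-dihydroxybenzaldehyde | O=Cc1ccc(O)c(O)c1 | starting material
12 | 3,4-bis(tert-butyldimethylsilyloxy)benzaldehyde | O=Cc1ccc(O[Si](C)(C)C(C)(C)C)c(O[Si](C)(C)C(C)(C)C)c1 | intermediate
13 | trimethylsilyl 3-[(2E)-4-(tert-butyldimethylsilyloxy)-3-methylbut-2-en-1-yl]-4-methoxy-2-(trimethylsilyloxy)benzoate | C[Si](C)(C)OC(=O)c1ccc(OC)c(C/C=C(\C)CO[Si](C)(C)C(C)(C)C)c1O[Si](C)(C)C | intermediate
14 | racemic 2-[3,4-bis(tert-butyldimethylsilyloxy)phenyl]-8-[(2E)-4-(tert-butyldimethylsilyloxy)-3-methylbut-2-en-1-yl]-7-methoxy-4H-1,3-benzodioxin-4-one | COc1ccc2c(c1C/C=C(\C)CO[Si](C)(C)C(C)(C)C)OC(c1ccc(O[Si](C)(C)C(C)(C)C)c(O[Si](C)(C)C(C)(C)C)c1)OC2=O | intermediate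
15 | racemic 2-[3,4-bis(tert-butyldimethylsilyloxy)phenyl]-8-[(2E)-4-(tert-butyldimethylsilyloxy)-3-methylbut-2-en-1-yl]-7-methoxy-4-methylidene-4H-1,3-benzodioxine | COc1ccc2c(c1C/C=C(\C)CO[Si](C)(C)C(C)(C)C)OC(c1ccc(O[Si](C)(C)C(C)(C)C)c(O[Si](C)(C)C(C)(C)C)c1)OC2=C | intermediate
16 | ring-opened contact ion pair (not isolated): aryl oxocarbenium ion carrying the ortho 1-(trimethylsilyloxy)ethenyl group, paired with the IDPi anion; cation shown, its Me3Si group is lent by the catalyst and returns to it | COc1ccc(C(O[Si](C)(C)C)=C)c([O+]=Cc2ccc(O[Si](C)(C)C(C)(C)C)c(O[Si](C)(C)C(C)(C)C)c2)c1C/C=C(\C)CO[Si](C)(C)C(C)(C)C | intermediate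
17 | (2S)-2-[3,4-bis(tert-butyldimethylsilyloxy)phenyl]-8-[(2E)-4-(tert-butyldimethylsilyloxy)-3-methylbut-2-en-1-yl]-7-methoxy-2,3-dihydro-4H-chromen-4-one | COc1ccc2c(c1C/C=C(\C)CO[Si](C)(C)C(C)(C)C)O[C@H](c1ccc(O[Si](C)(C)C(C)(C)C)c(O[Si](C)(C)C(C)(C)C)c1)CC2=O | intermediate
18 | (2S)-2-(3,4-dihydroxyphenyl)-8-[(2E)-4-hydroxy-3-methylbut-2-en-1-yl]-7-methoxy-2,3-dihydro-4H-chromen-4-one (CNP0503781.1) | COc1ccc2c(c1C/C=C(\C)CO)O[C@H](c1ccc(O)c(O)c1)CC2=O | target

**Step count and risks**

Total step count: 12. Longest linear sequence: 11 steps (steps 1 to 6 and 8 to 12; step 7 prepares the aldehyde branch).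

Steps most likely to fail:

1. Step 11. Facial discrimination within the ion pair may be poor, or the enol acetal may be lost by protonation at the methylidene carbon, by hydrolysis, or by Prins capture of the cation by the side-chain alkene. The fallback leaves the enol-acetal strategy and uses known chemistry; it sets out from acid 10 and comes back at 17. Acid 10 would be treated with MeLi (3.5 equiv, THF, 0 °C) to give the methyl ketone 1-[3-[(2E)-4-(tert-butyldimethylsilyloxy)-3-methylbut-2-en-1-yl]-2-hydroxy-4-methoxyphenyl]ethanone F1. Condensation with N,N-dimethylformamide dimethyl acetal (toluene, 90 °C) would give the enaminone (2E)-1-[3-[(2E)-4-(tert-butyldimethylsilyloxy)-3-methylbut-2-en-1-yl]-2-hydroxy-4-methoxyphenyl]-3-(dimethylamino)prop-2-en-1-one F2. Cyclisation with loss of dimethylamine (PPTS, toluene, 60 °C) would give the chromone 8-[(2E)-4-(tert-butyldimethylsilyloxy)-3-methylbut-2-en-1-yl]-7-methoxy-4H-chromen-4-one F3. Separately, commercial 4-bromobenzene-1,2-diol would be silylated (TBSCl, imidazole, DMF) to 4-bromo-1,2-bis(tert-butyldimethylsilyloxy)benzene F4 and converted (n-BuLi, THF, −78 °C; B(O-i-Pr)3; aqueous NH4Cl) into [3,4-bis(tert-butyldimethylsilyloxy)phenyl]boronic acid F5. Enantioselective conjugate addition of the boronic acid to the chromone with Pd(OCOCF3)2 and the t-BuPyOx ligand antipode that gives the 2S product (NH4PF6, H2O, ClCH2CH2Cl, 60 °C), a known asymmetric arylation of chromones, should give 17, and step 12 follows.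

2. Step 10. The acylal lactone may undergo thermal cycloreversion during the methylenation, or the acid-labile enol acetal may isomerise or hydrolyse on isolation. The fallback makes the exocyclic enol ether by elimination and not by carbonyl methylenation; it sets out from ester 9 (with aldehyde 12) and comes back at 15. Ester 9 would be homologated with chloromethyllithium generated in its presence (ICH2Cl, MeLi·LiBr in excess, THF, −78 °C, the first equivalent being spent on the phenol; AcOH quench at −78 °C) to the chloromethyl ketone 1-[3-[(2E)-4-(tert-butyldimethylsilyloxy)-3-methylbut-2-en-1-yl]-2-hydroxy-4-methoxyphenyl]-2-chloroethanone F6. Luche reduction (NaBH4, CeCl3·7H2O, MeOH, −40 °C, chosen to avoid phenoxide displacement of the chloride) would give the racemic chlorohydrin 2-[(2E)-4-(tert-butyldimethylsilyloxy)-3-methylbut-2-en-1-yl]-6-(2-chloro-1-hydroxyethyl)-3-methoxyphenol F7. Acetalisation with aldehyde 12 (PPTS, benzene, azeotropic removal of water) would give 2-[3,4-bis(tert-butyldimethylsilyloxy)phenyl]-8-[(2E)-4-(tert-butyldimethylsilyloxy)-3-methylbut-2-en-1-yl]-4-(chloromethyl)-7-methoxy-4H-1,3-benzodioxine F8 as a mixture of diastereomers. Dehydrohalogenation (NaI catalytic, DBU, DMF, 80 °C), the known way to exocyclic enol ethers from halomethyl acetals, removes the only β-hydrogen (at C4) and should give 15.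

3. Step 9. The silyl triflate may ionise the product acylal and reverse the condensation, or closure at the hindered, weakly nucleophilic aryl silyl ether may be sluggish. The fallback delivers the acetal carbon as a preformed acetal and closes the ring by thermodynamic Brønsted-acid acetal exchange on the free hydroxy acid, which avoids both the silylated acid 13 and the silyl triflate; it sets out from acid 10 and aldehyde 12 and comes back at 14. Aldehyde 12 would be converted (HC(OMe)3, PPTS catalytic, MeOH, 23 °C) into 3,4-bis(tert-butyldimethylsilyloxy)benzaldehyde dimethyl acetal F9. Heating this acetal with acid 10 (PPTS catalytic, benzene, reflux through 5 Å molecular sieves to remove methanol) should give 14.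

**Further compounds**

F1 | step 11 | 1-[3-[(2E)-4-(tert-butyldimethylsilyloxy)-3-methylbut-2-en-1-yl]-2-hydroxy-4-methoxyphenyl]ethanone | CC(=O)c1ccc(OC)c(C/C=C(\C)CO[Si](C)(C)C(C)(C)C)c1O
F2 | step 11 | (2E)-1-[3-[(2E)-4-(tert-butyldimethylsilyloxy)-3-methylbut-2-en-1-yl]-2-hydroxy-4-methoxyphenyl]-3-(dimethylamino)prop-2-en-1-one | CN(C)/C=C/C(=O)c1ccc(OC)c(C/C=C(\C)CO[Si](C)(C)C(C)(C)C)c1O
F3 | step 11 | 8-[(2E)-4-(tert-butyldimethylsilyloxy)-3-methylbut-2-en-1-yl]-7-methoxy-4H-chromen-4-one | COc1ccc2c(c1C/C=C(\C)CO[Si](C)(C)C(C)(C)C)occc2=O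
F4 | step 11 | 4-bromo-1,2-bis(tert-butyldimethylsilyloxy)benzene | Brc1ccc(O[Si](C)(C)C(C)(C)C)c(O[Si](C)(C)C(C)(C)C)c1
F5 | step 11 | [3,4-bis(tert-butyldimethylsilyloxy)phenyl]boronic acid | OB(O)c1ccc(O[Si](C)(C)C(C)(C)C)c(O[Si](C)(C)C(C)(C)C)c1
F6 | step 10 | 1-[3-[(2E)-4-(tert-butyldimethylsilyloxy)-3-methylbut-2-en-1-yl]-2-hydroxy-4-methoxyphenyl]-2-chloroethanone | COc1ccc(C(=O)CCl)c(O)c1C/C=C(\C)CO[Si](C)(C)C(C)(C)C
F7 | step 10 | racemic 2-[(2E)-4-(tert-butyldimethylsilyloxy)-3-methylbut-2-en-1-yl]-6-(2-chloro-1-hydroxyethyl)-3-methoxyphenol | COc1ccc(C(O)CCl)c(O)c1C/C=C(\C)CO[Si](C)(C)C(C)(C)C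
F8 | step 10 | 2-[3,4-bis(tert-butyldimethylsilyloxy)phenyl]-8-[(2E)-4-(tert-butyldimethylsilyloxy)-3-methylbut-2-en-1-yl]-4-(chloromethyl)-7-methoxy-4H-1,3-benzodioxine (mixture of diastereomers) | COc1ccc2c(c1C/C=C(\C)CO[Si](C)(C)C(C)(C)C)OC(c1ccc(O[Si](C)(C)C(C)(C)C)c(O[Si](C)(C)C(C)(C)C)c1)OC2CCl
F9 | step 9 | 3,4-bis(tert-butyldimethylsilyloxy)benzaldehyde dimethyl acetal | COC(OC)c1ccc(O[Si](C)(C)C(C)(C)C)c(O[Si](C)(C)C(C)(C)C)c1
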